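**Plan**

- Retrosynthetic cuts, in order: the cyclohexene bonds C3''–C4'' and C5''–C6'' (Diels–Alder of a dehydroprenyl flavanonol with a 2'-hydroxychalcone); the aryl–dienyl bond at C3' of ring B (Stille); the C3–O bond (Rubottom); the C2–C3 bond of ring C (carbene C–H insertion); the O1–CH2 ether bond (Mitsunobu).
- Forward: rings A and B are joined as an aryl benzyl ether, the methyl ketone is turned into a diazoketone, ring C is closed, C3 is oxygenated, the diene is attached, the cyclohexene is formed last, and one deprotection ends the route.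
- Enabling feature: C2 of ring C is benzylic to the 2,4-dioxygenated ring B and α to the ring oxygen O1, so its C–H bond in the open ether is hydridic; C3 is α to the C4 ketone, so it can be a diazo (carbene) carbon placed 1,6 to that C–H bond.
- Stereochemistry: C2 is set by a chiral dirhodium catalyst; C3 is relayed from C2 (epoxidation anti to the aryl group); C3'', C4'' and C5'' are set together by a chiral VANOL–boron complex in an exo Diels–Alder reaction.
- Helpers: the diazo group (lost as N2), iodine at C3' (coupling handle), MOM and TES groups (removed together at the end).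

Key step: step 7

Assumption: the enantiomer of Rh2(PTTL)4 that gives 12 is used in step 7. The sense of induction of the (S)-VANOL borate in step 14 is taken as drawn; should it give the opposite sense, its mirror-image form is used and nothing else changes.

**Route**

Step 1
Reactants: 1 2-iodoresorcinol
Product: 3 2,4-dihydroxy-3-iodobenzaldehyde, via iminium chloride 2 (not isolated)
Conditions: POCl3, DMF, MeCN, 0 °C → rt; then H2O, 50 °C
Reagents that add atoms: N,N-dimethylformamide CN(C)C=O; water O
Why: Vilsmeier–Haack formylation, in which the chloroiminium ion attacks the only ring position activated by both hydroxyls (ortho to one, para to the other) and hydrolysis of 2 frees the aldehyde.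

Step 2
Reactants: 3 2,4-dihydroxy-3-iodobenzaldehyde
Product: 4 3-iodo-2,4-bis(methoxymethoxy)benzaldehyde
Conditions: NaH, MOMCl, DMF, 0 °C → rt
Reagents that add atoms: chloromethyl methyl ether COCCl
Why: Williamson-type O-alkylation of the disodium phenoxide, which is needed because the 2-OH is chelated to the aldehyde and flanked by iodine.

Step 3
Reactants: 4 3-iodo-2,4-bis(methoxymethoxy)benzaldehyde
Product: 5 [3-iodo-2,4-bis(methoxymethoxy)phenyl]methanol
Conditions: NaBH4, MeOH/THF, 0 °C
Reagents that add atoms: none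
Why: Chemoselective hydride reduction of the aldehyde; the aryl iodide and the acetals are inert to NaBH4.

Step 4
Reactants: 6 2',4'-dihydroxyacetophenone
Product: 7 1-[2-hydroxy-4-(methoxymethoxy)phenyl]ethan-1-one
Conditions: MOMCl (1.05 equiv), K2CO3, acetone, rt
Reagents that add atoms: chloromethyl methyl ether COCCl
Why: Williamson-type mono-alkylation at the 4-OH, because the 2-OH is hydrogen-bonded to the ketone and much less nucleophilic.

Step 5
Reactants: 5 [3-iodo-2,4-bis(methoxymethoxy)phenyl]methanol; 7 1-[2-hydroxy-4-(methoxymethoxy)phenyl]ethan-1-one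
Product: 8 1-[2-{[3-iodo-2,4-bis(methoxymethoxy)phenyl]methoxy}-4-(methoxymethoxy)phenyl]ethan-1-one
Conditions: PPh3, DIAD, THF, 0 °C → rt
Reagents that add atoms: none
Why: Mitsunobu etherification of the chelated phenol with the primary benzylic alcohol joins rings A and B through O1 and the future C2 without handling the electron-rich benzyl group as a free halide.

Step 6
Reactants: 8 1-[2-{[3-iodo-2,4-bis(methoxymethoxy)phenyl]methoxy}-4-(methoxymethoxy)phenyl]ethan-1-one
Product: 10 2-diazo-1-[2-{[3-iodo-2,4-bis(methoxymethoxy)phenyl]methoxy}-4-(methoxymethoxy)phenyl]ethan-1-one, via trifluoroacetyl diketone 9 (not isolated)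
Conditions: LiHMDS, THF, −78 °C; CF3CO2CH2CF3; cold dilute HCl wash; then MsN3, Et3N, H2O, MeCN, rt
Reagents that add atoms: methanesulfonyl azide CS(=O)(=O)N=[N+]=[N-]
Why: Detrifluoroacetylative diazo transfer, in which the lithium enolate of the methyl ketone is C-trifluoroacetylated to 9 and the activated methylene then takes the diazo group from MsN3 with loss of the trifluoroacetyl group as the sulfonamide.

Step 7
Reactants: 10 2-diazo-1-[2-{[3-iodo-2,4-bis(methoxymethoxy)phenyl]methoxy}-4-(methoxymethoxy)phenyl]ethan-1-one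
Product: 12 (2S)-2-[3-iodo-2,4-bis(methoxymethoxy)phenyl]-7-(methoxymethoxy)-2,3-dihydro-4H-chromen-4-one, via rhodium carbene 11 (not isolated)
Conditions: Rh2(PTTL)4 [dirhodium tetrakis(N-phthaloyl-tert-leucinate)] (1 mol %) of the handedness required for (2S)-12, CH2Cl2, 0 °C, slow addition of 10
Reagents that add atoms: none
Why: Loss of N2 from 10 at the chiral dirhodium tetracarboxylate (divalent rhodium) gives the electrophilic acyl carbene 11, which inserts in one concerted, hydride-transfer-like, three-centre step into a benzylic OCH2 C–H bond, the carbene carbon becoming C3 and the ether carbon C2 of the flavanone. The closest known reaction type is the intramolecular C–H insertion of ortho-alkoxyaryl diazoketones to chroman-4-ones under chiral dirhodium carboxylates. Ring C closes as a six-membered ring by 1,6-insertion, the smallest C–H insertion open to 11 because the 1,5-position is the ether oxygen itself. The one new stereocentre, C2, is set by the catalyst, whose ligand pocket tells the two enantiotopic benzylic hydrogens apart, and the configuration needed is 2S. The step needs chemoselectivity for C–H insertion over attack of the ether oxygen on the carbene (five-membered oxonium ylide, then [1,2]-Stevens benzyl shift to a 2-benzylbenzofuran-3-one), over Buchner-type attack on ring B and over carbene dimerisation; the hydridic C–H bond (α-oxygen plus the 2,4-dioxygenated ring B), the low nucleophilicity of an aryl ether oxygen ortho to the acyl group, the carboxylate ligands and the slow addition should secure it.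

Step 8
Reactants: 12 (2S)-2-[3-iodo-2,4-bis(methoxymethoxy)phenyl]-7-(methoxymethoxy)-2,3-dihydro-4H-chromen-4-one
Product: 13 triethyl({(2S)-2-[3-iodo-2,4-bis(methoxymethoxy)phenyl]-7-(methoxymethoxy)-2H-chromen-4-yl}oxy)silane
Conditions: TESOTf, Et3N, CH2Cl2, −78 → 0 °C
Reagents that add atoms: triethylsilyl trifluoromethanesulfonate CC[Si](CC)(CC)OS(=O)(=O)C(F)(F)F
Why: Soft enolisation (O-silylation, then deprotonation by the amine) forms the only possible enol ether, C3=C4, without a free enolate, so that β-elimination of O1 and loss of the C2 configuration are avoided.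

Step 9
Reactants: 13 triethyl({(2S)-2-[3-iodo-2,4-bis(methoxymethoxy)phenyl]-7-(methoxymethoxy)-2H-chromen-4-yl}oxy)silane
Product: 15 (2R,3R)-2-[3-iodo-2,4-bis(methoxymethoxy)phenyl]-7-(methoxymethoxy)-3-[(triethylsilyl)oxy]-2,3-dihydro-4H-chromen-4-one, via silyloxy epoxide 14 (not isolated)
Conditions: mCPBA, CH2Cl2, −20 → 0 °C
Reagents that add atoms: meta-chloroperoxybenzoic acid O=C(OO)c1cccc(Cl)c1
Why: Rubottom oxidation, in which the peracid epoxidises the enol ether on the face anti to the C2 aryl group and 14 opens with 1,4-silyl migration, so the C3–O bond is set trans to the aryl group by substrate control.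

Step 10
Reactants: 16 2-methylbut-1-en-3-yne
Product: 17 tributyl[(1E)-3-methylbuta-1,3-dien-1-yl]stannane
Conditions: Bu3SnH, PdCl2(PPh3)2 (2 mol %), THF, 0 °C → rt
Reagents that add atoms: tributyltin hydride CCCC[SnH](CCCC)CCCC
Why: Palladium-catalysed syn-hydrostannation of the terminal alkyne places tin at the terminal carbon and gives the E-dienylstannane.

Step 11
Reactants: 15 (2R,3R)-2-[3-iodo-2,4-bis(methoxymethoxy)phenyl]-7-(methoxymethoxy)-3-[(triethylsilyl)oxy]-2,3-dihydro-4H-chromen-4-one; 17 tributyl[(1E)-3-methylbuta-1,3-dien-1-yl]stannane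
Product: 18 (2R,3R)-7-(methoxymethoxy)-2-{2,4-bis(methoxymethoxy)-3-[(1E)-3-methylbuta-1,3-dien-1-yl]phenyl}-3-[(triethylsilyl)oxy]-2,3-dihydro-4H-chromen-4-one
Conditions: Pd2(dba)3 (5 mol %), AsPh3, CuI, DMF, 50 °C
Reagents that add atoms: none
Why: Stille coupling under neutral conditions (zerovalent palladium, CuI co-catalysis) replaces the iodine between the two MOM ethers by the dienyl group with retention of the E geometry and without enolising the ketone.

Step 12
Reactants: 19 2,4-dihydroxybenzaldehyde
Product: 20 2,4-bis(methoxymethoxy)benzaldehyde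
Conditions: NaH, MOMCl, DMF, 0 °C → rt
Reagents that add atoms: chloromethyl methyl ether COCCl
Why: Williamson-type O-alkylation of both phenoxides, the sodium salt overcoming the chelation of the 2-OH.

Step 13
Reactants: 7 1-[2-hydroxy-4-(methoxymethoxy)phenyl]ethan-1-one; 20 2,4-bis(methoxymethoxy)benzaldehyde
Product: 22 (E)-3-[2,4-bis(methoxymethoxy)phenyl]-1-[2-hydroxy-4-(methoxymethoxy)phenyl]prop-2-en-1-one, via aldol adduct 21 (not isolated)
Conditions: KOH, EtOH/H2O, rt
Reagents that add atoms: none
Why: Claisen–Schmidt condensation, in which aldol addition to 21 and E1cB dehydration give the E-enone while the 2'-OH stays free as its phenoxide.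

Step 14
Reactants: 18 (2R,3R)-7-(methoxymethoxy)-2-{2,4-bis(methoxymethoxy)-3-[(1E)-3-methylbuta-1,3-dien-1-yl]phenyl}-3-[(triethylsilyl)oxy]-2,3-dihydro-4H-chromen-4-one; 22 (E)-3-[2,4-bis(methoxymethoxy)phenyl]-1-[2-hydroxy-4-(methoxymethoxy)phenyl]prop-2-en-1-one
Product: 24 (2R,3R)-2-{3-[(1R,5S,6R)-5-[2,4-bis(methoxymethoxy)phenyl]-6-[2-hydroxy-4-(methoxymethoxy)benzoyl]-3-methylcyclohex-2-en-1-yl]-2,4-bis(methoxymethoxy)phenyl}-7-(methoxymethoxy)-3-[(triethylsilyl)oxy]-2,3-dihydro-4H-chromen-4-one, via chalcone borate 23 (not isolated)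
Conditions: (S)-VANOL, BH3·THF, AcOH, THF, 0 °C → rt, then 22 (H2 evolution complete, no B–H left); then 18, rt; aqueous work-up; chromatographic removal of the endo isomer
Reagents that add atoms: none
Why: Diels–Alder reaction of the boron-chelated s-cis enone 23 with diene 18, in which the CH2 terminus of the diene bonds to the β-carbon (ortho/para-type regiochemistry), the exo transition state (carbonyl away from the diene) gives the all-trans ring, and the VANOL wall selects the enone face, so that C3'', C4'' and C5'' are set as R, R and S by reagent control.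

Step 15
Reactants: 24 the hexakis-MOM 3-O-TES cycloadduct named in step 14
Product: 25 guangsangon K
Conditions: HCl (3 M in MeOH), THF, rt → 40 °C
Reagents that add atoms: none
Why: Acid-catalysed methanolysis of the six aryl MOM acetals and of the TES ether in one operation; the all-trans adduct cannot ketalise and the trisubstituted ring alkene should survive as prenyl groups do under such conditions.

**Compound list**

1 | 2-iodoresorcinol (2-iodobenzene-1,3-diol) | Oc1cccc(O)c1I | starting material
2 | N-[(2,4-dihydroxy-3-iodophenyl)methylidene]-N-methylmethanaminium chloride | C[N+](C)=Cc1ccc(O)c(I)c1O.[Cl-] | intermediate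
3 | 2,4-dihydroxy-3-iodobenzaldehyde | O=Cc1ccc(O)c(I)c1O | intermediate
4 | 3-iodo-2,4-bis(methoxymethoxy)benzaldehyde | O=Cc1ccc(OCOC)c(I)c1OCOC | intermediate
5 | [3-iodo-2,4-bis(methoxymethoxy)phenyl]methanol | OCc1ccc(OCOC)c(I)c1OCOC | intermediate
6 | 2',4'-dihydroxyacetophenone | CC(=O)c1ccc(O)cc1O | starting material
7 | 1-[2-hydroxy-4-(methoxymethoxy)phenyl]ethan-1-one | CC(=O)c1ccc(OCOC)cc1O | intermediate
8 | 1-[2-{[3-iodo-2,4-bis(methoxymethoxy)phenyl]methoxy}-4-(methoxymethoxy)phenyl]ethan-1-one | CC(=O)c1ccc(OCOC)cc1OCc1ccc(OCOC)c(I)c1OCOC | intermediate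
9 | 4,4,4-trifluoro-1-[2-{[3-iodo-2,4-bis(methoxymethoxy)phenyl]methoxy}-4-(methoxymethoxy)phenyl]butane-1,3-dione | O=C(CC(=O)C(F)(F)F)c1ccc(OCOC)cc1OCc1ccc(OCOC)c(I)c1OCOC | intermediate
10 | 2-diazo-1-[2-{[3-iodo-2,4-bis(methoxymethoxy)phenyl]methoxy}-4-(methoxymethoxy)phenyl]ethan-1-one | [N-]=[N+]=CC(=O)c1ccc(OCOC)cc1OCc1ccc(OCOC)c(I)c1OCOC | intermediate
11 | dirhodium-bound acyl carbene formed from 10 (SMILES shows one rhodium atom; the second rhodium and the four carboxylate ligands are not drawn) | [Rh]=CC(=O)c1ccc(OCOC)cc1OCc1ccc(OCOC)c(I)c1OCOC | intermediate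
12 | (2S)-2-[3-iodo-2,4-bis(methoxymethoxy)phenyl]-7-(methoxymethoxy)-2,3-dihydro-4H-chromen-4-one | Ic1c(OCOC)ccc([C@H]2Oc3cc(OCOC)ccc3C(=O)C2)c1OCOC | intermediate
13 | triethyl({(2S)-2-[3-iodo-2,4-bis(methoxymethoxy)phenyl]-7-(methoxymethoxy)-2H-chromen-4-yl}oxy)silane | Ic1c(OCOC)ccc([C@H]2Oc3cc(OCOC)ccc3C(O[Si](CC)(CC)CC)=C2)c1OCOC | intermediate
14 | (2R)-3,4-epoxy-2-[3-iodo-2,4-bis(methoxymethoxy)phenyl]-7-(methoxymethoxy)-4-[(triethylsilyl)oxy]chromane, epoxide oxygen trans to the 2-aryl group | Ic1c(OCOC)ccc([C@H]2Oc3cc(OCOC)ccc3[C@]3(O[Si](CC)(CC)CC)O[C@H]23)c1OCOC | intermediate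
15 | (2R,3R)-2-[3-iodo-2,4-bis(methoxymethoxy)phenyl]-7-(methoxymethoxy)-3-[(triethylsilyl)oxy]-2,3-dihydro-4H-chromen-4-one (2,3-trans) | Ic1c(OCOC)ccc([C@H]2Oc3cc(OCOC)ccc3C(=O)[C@@H]2O[Si](CC)(CC)CC)c1OCOC | intermediate
16 | 2-methylbut-1-en-3-yne | C=C(C)C#C | starting material
17 | tributyl[(1E)-3-methylbuta-1,3-dien-1-yl]stannane | C=C(C)/C=C/[Sn](CCCC)(CCCC)CCCC | intermediate
18 | (2R,3R)-7-(methoxymethoxy)-2-{2,4-bis(methoxymethoxy)-3-[(1E)-3-methylbuta-1,3-dien-1-yl]phenyl}-3-[(triethylsilyl)oxy]-2,3-dihydro-4H-chromen-4-one | C=C(C)/C=C/c1c(OCOC)ccc([C@H]2Oc3cc(OCOC)ccc3C(=O)[C@@H]2O[Si](CC)(CC)CC)c1OCOC | intermediate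
19 | 2,4-dihydroxybenzaldehyde | O=Cc1ccc(O)cc1O | starting material
20 | 2,4-bis(methoxymethoxy)benzaldehyde | O=Cc1ccc(OCOC)cc1OCOC | intermediate
21 | 3-[2,4-bis(methoxymethoxy)phenyl]-3-hydroxy-1-[2-hydroxy-4-(methoxymethoxy)phenyl]propan-1-one (racemic) | O=C(CC(O)c1ccc(OCOC)cc1OCOC)c1ccc(OCOC)cc1O | intermediate
22 | (E)-3-[2,4-bis(methoxymethoxy)phenyl]-1-[2-hydroxy-4-(methoxymethoxy)phenyl]prop-2-en-1-one | O=C(/C=C/c1ccc(OCOC)cc1OCOC)c1ccc(OCOC)cc1O | intermediate
23 | borate of 22 with (S)-VANOL [(S)-3,3'-diphenyl-2,2'-binaphthalene-1,1'-diol]: boron carries the 2'-phenolate oxygen of 22 and both naphtholate oxygens and is chelated by the enone carbonyl (the S axis is not encoded in the SMILES) | COCOc1ccc(/C=C/C(=O)c2ccc(OCOC)cc2OB2Oc3c(-c4c(O2)c5ccccc5cc4-c4ccccc4)c(-c4ccccc4)cc4ccccc34)c(OCOC)c1 | intermediate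
24 | (2R,3R)-2-{3-[(1R,5S,6R)-5-[2,4-bis(methoxymethoxy)phenyl]-6-[2-hydroxy-4-(methoxymethoxy)benzoyl]-3-methylcyclohex-2-en-1-yl]-2,4-bis(methoxymethoxy)phenyl}-7-(methoxymethoxy)-3-[(triethylsilyl)oxy]-2,3-dihydro-4H-chromen-4-one (all-trans cyclohexene) | CC1=C[C@@H](c2c(OCOC)ccc([C@H]3Oc4cc(OCOC)ccc4C(=O)[C@@H]3O[Si](CC)(CC)CC)c2OCOC)[C@H](C(=O)c2ccc(OCOC)cc2O)[C@@H](c2ccc(OCOC)cc2OCOC)C1 | intermediate
25 | guangsangon K, (2R,3R)-2-{3-[(1R,5S,6R)-6-(2,4-dihydroxybenzoyl)-5-(2,4-dihydroxyphenyl)-3-methylcyclohex-2-en-1-yl]-2,4-dihydroxyphenyl}-3,7-dihydroxy-2,3-dihydro-4H-chromen-4-one | CC1=C[C@@H](c2c(O)ccc([C@H]3Oc4cc(O)ccc4C(=O)[C@@H]3O)c2O)[C@H](C(=O)c2ccc(O)cc2O)[C@@H](c2ccc(O)cc2O)C1 | target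

**Step count and risks**

Total steps: 15. Longest linear sequence: 11 steps (steps 1, 2, 3, 5, 6, 7, 8, 9, 11, 14, 15; compounds 1 → 3 → 4 → 5 → 8 → 10 → 12 → 13 → 15 → 18 → 24 → 25).

The three steps most likely to fail:

1. Step 7. The carbene may be diverted to the oxonium ylide and a Stevens benzyl shift, or the catalyst may tell the two benzylic hydrogens apart only poorly. Fallback: the ring is closed at O1–C2 instead. Claisen–Schmidt condensation of aldehyde 4 with ketone 7 (KOH, EtOH) should give (E)-1-[2-hydroxy-4-(methoxymethoxy)phenyl]-3-[3-iodo-2,4-bis(methoxymethoxy)phenyl]prop-2-en-1-one F1. An organocatalytic enantioselective intramolecular oxa-Michael addition (quinine- or quinidine-derived bifunctional thiourea, the pseudoenantiomer being chosen for the required face; toluene) should then cyclise it to flavanone 12, where the route is rejoined; any shortfall in enantiomeric purity would be removed later as a diastereomer of 24.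

2. Step 14. The exo/endo ratio or the facial selectivity of the boron-templated cycloaddition may be poor, or the bulky diene may react sluggishly. Fallback: stereocontrol is moved from reagent control to separation. The unchanged partners 18 and 22 are combined under electron-transfer catalysis with silica-supported silver nanoparticles (Ag on SiO2, CH2Cl2, 50 °C), which needs no chelating template. Because 18 is already a single enantiomer, all exo and endo adducts are diastereomers, and 24 is isolated by preparative HPLC. This fallback makes no new compound (F0).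

3. Step 15. Acid may add a phenol across the cyclohexene double bond or leave the deprotection incomplete. Fallback: Brønsted-acid solvolysis is replaced by silyl transfer. Treatment of 24 with TMSOTf and 2,2'-bipyridyl (MeCN, 0 °C) should convert every aryl MOM ether, and the free phenol, into trimethylsilyl ethers, giving the heptakis(trimethylsilyl) 3-O-triethylsilyl ether of guangsangon K F2. Buffered HF·pyridine (THF, 0 °C) should then remove all silyl groups under nearly neutral conditions and give 25.

**Further compounds**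

F1 | step 7 | (E)-1-[2-hydroxy-4-(methoxymethoxy)phenyl]-3-[3-iodo-2,4-bis(methoxymethoxy)phenyl]prop-2-en-1-one | O=C(/C=C/c1ccc(OCOC)c(I)c1OCOC)c1ccc(OCOC)cc1O
F0 | step 14 | none | none
F2 | step 15 | heptakis(trimethylsilyl) 3-O-triethylsilyl ether of guangsangon K | CC1=C[C@@H](c2c(O[Si](C)(C)C)ccc([C@H]3Oc4cc(O[Si](C)(C)C)ccc4C(=O)[C@@H]3O[Si](CC)(CC)CC)c2O[Si](C)(C)C)[C@H](C(=O)c2ccc(O[Si](C)(C)C)cc2O[Si](C)(C)C)[C@@H](c2ccc(O[Si](C)(C)C)cc2O[Si](C)(C)C)C1
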